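A one-step world has one rate and one smooth curve, but the electrophile below loses a lump early and then falls along a nearly straight line.

common to all: electrophile 0.050 M

|  | free base | protonated nucleophile | remark | time |
|---|---|---|---|---|
| Wednesday's | 0.31 equiv | 2 equiv | run made earlier |  |
| Saturday's | 0.43 equiv | 2 equiv | run made earlier |  |
| Tuesday's | 0.62 equiv | 2 equiv | run made earlier |  |
| north-west | 0.300 equiv | 2.00 equiv |  | 2.0 min |
| east | 0.600 equiv | 2.00 equiv |  | 2.0 min |

- Wednesday's (time / s: electrophile / %, target / %): 10.0: 91.3, 7.0; 30.0: 84.5, 12.1; 60.0: 79.2, 17.3; 80.0: 75.7, 19.9; 120: 68.8, 25.5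
- Saturday's (time / s: electrophile / %, target / %): 25.0: 82.4, 15.2; 50.0: 76.5, 19.5; 80.0: 71.4, 23.1; 90.0: 69.3, 25.1; 120: 65.3, 28.7
- Tuesday's (time / s: electrophile / %, target / %): 10.0: 85.3, 12.4; 30.0: 74.8, 21.0; 60.0: 68.0, 25.4; 80.0: 64.2, 28.7; 120: 58.7, 33.8

(each reading ± 0.3 percentage points)

- a reading or a percentage of target counts all its forms, free or not

* part of the electrophile that has reacted at the end, north-west
* part of the electrophile that has reacted at the end, east
* what raising the equivalents of free base from its lowest to its highest value here does to the part of the electrophile that has reacted (changes below 5 percentage points count as none) (no change / it falls / it rises)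

So I read two amounts. The drift is the slope of the straight part. From 30.0 s to 120 s the electrophile falls by 0.105 min⁻¹ of its charge on Wednesday and by 0.107 min⁻¹ on Tuesday, though Tuesday had twice the free base. I take the mean, s = 0.106 min⁻¹.

I take the burst to be what free base adds. At 120 s, Tuesday's electrophile stands 10 percentage points below Wednesday's, so g = 0.326 of the charge per equivalent.

Their ratio gives the crossing time, the moment at which the drift has caught up with the burst:

t× = g × equivalents / s

part reacted = s × (t + t×)

For north-west t× = 55.3 s, and for east t× = 111 s. Both crossings come earlier than the asked 2.0 min, so in my reckoning the drift outweighs the burst in both flasks. I get 31.0% for north-west and 40.7% for east, a rise of 9.7 points, more than the 5 points that counts.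

The forecast says 30.9% and 40.6%, close to mine, and it rises. Of the burst it says “so it scales with the base”.

The flasks give 30.4% for north-west and 40.3% for east: it rises, by 9.9 points.

    target ⇌ isomer of the product (K = 0.240, k = 0.0640 s⁻¹)
    acid set free + free base ⇌ salt of the base, settled at all times (K = 19000 L mol⁻¹)
    nucleophile + acid set free ⇌ protonated nucleophile, settled at all times (K = 24000 L mol⁻¹)
    electrophile + nucleophile → acid set free + target (k = 0.940 L mol⁻¹ s⁻¹)
    acid set free → by-product carried off (k = 0.110 s⁻¹)
    nucleophile + target ⇌ idle adduct, settled at all times (K = 24.0 L mol⁻¹)

The neighbouring flask is north-west with 1.20 equiv of free base, read at the same 2.0 min. Its crossing scales with the free base to 221 s, later than the reading, so in my reckoning the burst outweighs the drift there, and s × (t + t×) gives 60.2%. In that flask 59.6% of the electrophile has reacted.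

(The numbers in the tables were computed with constants of no real substance, and the scatter is random.)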